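A direct plan would close the chromone first and grow ring B on it. 7-Benzyloxy-3-formylchromone A1 would be converted into the nitrovinyl chromone A2, a Diels–Alder reaction with 2,3-dimethoxybutadiene would give the nitrocyclohexene A3, and denitration, dehydrogenation to the benzyl-protected isoflavone A4 and a benzyl-to-prenyl exchange would finish. Its weakest steps would be:
- the cycloaddition, because the nitrovinyl chromone would offer a second electrophilic site at C2 and could polymerise at the temperature needed;
- the tin-hydride removal of an unactivated secondary nitro group, because the radical C–N fragmentation would be slow and would need a large excess of stannane;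
- the protecting-group exchange together with the ring B dehydrogenation before it, three operations that would add no skeletal complexity, with a hydrogenolysis that would endanger the C2=C3 bond.

The new route keeps both benzene rings intact from the start and makes pyranone ring C last, in one convergent [4+2] step. The O1–C8a–C4a–C4(=O) unit of the target is read as an o-quinone ketene, available from 4-prenyloxysalicylic acid by formal loss of water. C2=C3 with its aryl group is read as the enol ether of an arylacetaldehyde. Their hetero-Diels–Alder union would form C3–C4 and O1–C2 together, rearomatise ring A and, after loss of methanol, give the isoflavone with the prenyl ether already in place. No ring is built and aromatised, no nitro group is carried and removed, and no protecting group is needed.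

Key step: step 4

Remark on the chemistry: the target has no stereocentre; the enol ether partner is used as its E/Z mixture, since both isomers lead to the same product.

Step 1
Reactants: 1 methyl 2,4-dihydroxybenzoate; 2 prenyl bromide (1-bromo-3-methylbut-2-ene)
Product: 3 methyl 2-hydroxy-4-[(3-methylbut-2-en-1-yl)oxy]benzoate
Conditions: K2CO3 (1.2 equiv), 2 (1.05 equiv), acetone, 50 °C
Reagents that add atoms: none
Why: Williamson ether synthesis, selective for the 4-OH because the 2-OH is held in a hydrogen bond to the ester carbonyl and is both less acidic and less nucleophilic, while the 4-phenoxide (para to the ester) displaces bromide from the primary allylic halide by SN2 at oxygen.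

Step 2
Reactants: 3 methyl 2-hydroxy-4-[(3-methylbut-2-en-1-yl)oxy]benzoate
Product: 4 2-hydroxy-4-[(3-methylbut-2-en-1-yl)oxy]benzoic acid
Conditions: NaOH (4 equiv), MeOH–H2O, 60 °C; then 1 M HCl to pH 3, 0 °C
Reagents that add atoms: sodium hydroxide, [Na+].[OH-]
Why: Ester saponification by acyl–oxygen cleavage, to which the aryl prenyl ether and its trisubstituted alkene are inert, with a brief cold acidification that should spare the acid-sensitive prenyl ether.

Step 3
Reactants: 5 3,4-dimethoxybenzaldehyde (veratraldehyde); 6 (methoxymethyl)triphenylphosphonium chloride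
Product: 8 4-(2-methoxyethenyl)-1,2-dimethoxybenzene (E/Z mixture), via ylide 7 (not isolated)
Conditions: 6 (1.3 equiv), KOt-Bu (1.3 equiv), THF, 0 °C; then 5, 0 °C → rt; Et3N-deactivated silica
Reagents that add atoms: none
Why: Wittig methoxymethylenation of an aromatic aldehyde with the alkoxy-substituted ylide, a standard one-carbon homologation; the alkene geometry is not controlled and need not be, because both isomers carry the nucleophilic carbon next to the aryl group and the geometry is lost in step 4.

Step 4
Reactants: 4 2-hydroxy-4-[(3-methylbut-2-en-1-yl)oxy]benzoic acid; 8 4-(2-methoxyethenyl)-1,2-dimethoxybenzene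
Product: 12 7-prenyloxy-3',4'-dimethoxyisoflavone, via acid chloride 9 (not isolated), via quinone ketene 10 (not isolated), via 2-methoxychromanone 11 (not isolated)
Conditions: 4, Me2C=C(Cl)NMe2 (1.05 equiv), CH2Cl2, 0 °C → rt; added over 4 h to 8 (2 equiv), i-Pr2NEt (2.5 equiv), PhMe, 60 °C; then DBU (0.3 equiv), rt
Reagents that add atoms: 1-chloro-N,N,2-trimethylprop-1-en-1-amine, CC(C)=C(Cl)N(C)C (its chlorine reaches only intermediate 9)
Why: Proposed new method: the chloroenamine should convert 4 into acid chloride 9 without releasing HCl, i-Pr2NEt should then remove the phenolic proton and expel chloride by 1,4-elimination to give o-quinone ketene 10, and the O=C–C=C=O unit of this dearomatised α-oxoketene should add as an electron-poor 1-oxadiene to the electron-rich alkene of 8 in an inverse-electron-demand hetero-Diels–Alder reaction (concerted and asynchronous, or stepwise through an oxocarbenium–enolate zwitterion, both paths ending at 11). The closest known reaction type is the [4+2] cycloaddition of acylketenes, generated from 1,3-dioxin-4-ones, with vinyl ethers to give 2-alkoxy-2,3-dihydro-4H-pyran-4-ones, together with the generation of o-quinone ketenes from salicylic acid derivatives and their capture by heteroatom nucleophiles. The one new ring, pyranone ring C, is closed by intermolecular [4+2] annulation that forms C3–C4 and O1–C2 together while ring A regains its aromaticity. Regiochemistry follows polarity, the nucleophilic aryl-bearing carbon of 8 bonding to the electrophilic ketene carbon (C4) and the methoxy-bearing carbon to the quinone oxygen (O1), so that the aryl group must end at C3; the stereocentres C2 and C3 of 11 are left uncontrolled because DBU removes the acidic C3–H and expels methoxide (E1cB) to give the achiral chromone. The step needs the enol ether to outrun self-condensation of 10 to salicylide oligomers and to be chosen over the unactivated prenyl alkene, which slow addition of 9 to excess 8 and the far higher HOMO of the enol ether should secure. A [2+2] addition to the ketene C=C bond is disfavoured because only the [4+2] mode restores the benzene ring.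

Compound list
1 | methyl 2,4-dihydroxybenzoate | COC(=O)c1ccc(O)cc1O | starting material
2 | prenyl bromide (1-bromo-3-methylbut-2-ene) | CC(C)=CCBr | starting material
3 | methyl 2-hydroxy-4-[(3-methylbut-2-en-1-yl)oxy]benzoate | COC(=O)c1ccc(OCC=C(C)C)cc1O | intermediate
4 | 2-hydroxy-4-[(3-methylbut-2-en-1-yl)oxy]benzoic acid | CC(C)=CCOc1ccc(C(=O)O)c(O)c1 | intermediate
5 | 3,4-dimethoxybenzaldehyde (veratraldehyde) | COc1ccc(C=O)cc1OC | starting material
6 | (methoxymethyl)triphenylphosphonium chloride | COC[P+](c1ccccc1)(c1ccccc1)c1ccccc1.[Cl-] | starting material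
7 | (methoxymethylidene)triphenylphosphorane (ylide, formed in the flask, not isolated) | COC=P(c1ccccc1)(c1ccccc1)c1ccccc1 | intermediate
8 | 4-(2-methoxyethenyl)-1,2-dimethoxybenzene (E/Z mixture, E isomer drawn) | CO/C=C/c1ccc(OC)c(OC)c1 | intermediate
9 | 2-hydroxy-4-[(3-methylbut-2-en-1-yl)oxy]benzoyl chloride (not isolated) | CC(C)=CCOc1ccc(C(=O)Cl)c(O)c1 | intermediate
10 | 3-[(3-methylbut-2-en-1-yl)oxy]-6-(oxomethylidene)cyclohexa-2,4-dien-1-one (o-quinone ketene, not isolated) | CC(C)=CCOC1=CC(=O)C(=C=O)C=C1 | intermediate
11 | 3-(3,4-dimethoxyphenyl)-2-methoxy-7-[(3-methylbut-2-en-1-yl)oxy]chroman-4-one (racemic mixture of cis and trans isomers at C2/C3, no configuration drawn; not isolated) | COC1Oc2cc(OCC=C(C)C)ccc2C(=O)C1c1ccc(OC)c(OC)c1 | intermediate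
12 | 7-prenyloxy-3',4'-dimethoxyisoflavone, i.e. 3-(3,4-dimethoxyphenyl)-7-[(3-methylbut-2-en-1-yl)oxy]-4H-chromen-4-one (achiral) | COc1ccc(-c2coc3cc(OCC=C(C)C)ccc3c2=O)cc1OC | target

Total step count: 4. Longest linear sequence: 3 steps (steps 1, 2 and 4); step 3 is a one-step branch.

Steps most likely to fail

Step 4 (proposed new method). The quinone ketene may self-condense to salicylide oligomers faster than it is trapped, or the chloroenamine may attack the phenol instead of the carboxyl group. The fallback uses known chemistry, sets out from ester 3 and returns at 12. The dianion of (3,4-dimethoxyphenyl)acetic acid (NaN(SiMe3)2, THF–DMF, −10 °C → rt) would be acylated by 3 in a Claisen-type condensation to give 2-(3,4-dimethoxyphenyl)-3-{2-hydroxy-4-[(3-methylbut-2-en-1-yl)oxy]phenyl}-3-oxopropanoic acid F1. F1 would lose carbon dioxide on mild acidification to give the deoxybenzoin 2-(3,4-dimethoxyphenyl)-1-{2-hydroxy-4-[(3-methylbut-2-en-1-yl)oxy]phenyl}ethan-1-one F2. Heating F2 with N,N-dimethylformamide dimethyl acetal (PhMe, 90 °C) would give the enaminone 2-(3,4-dimethoxyphenyl)-3-(dimethylamino)-1-{2-hydroxy-4-[(3-methylbut-2-en-1-yl)oxy]phenyl}prop-2-en-1-one F3, which should close at the phenol oxygen with loss of dimethylamine to give 12.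

Step 1. Alkylation may run on to the chelated 2-OH, or the ambident phenoxide may be prenylated at carbon. The fallback sets out from prenyl bromide 2 and returns at acid 4, bypassing steps 1 and 2. 2,4-Dihydroxybenzoic acid would be condensed with acetone (trifluoroacetic anhydride, trifluoroacetic acid) to 7-hydroxy-2,2-dimethyl-4H-1,3-benzodioxin-4-one F4, in which the carboxyl group and the ortho hydroxyl are tied up in one ring. Its single free hydroxyl would be alkylated with 2 (K2CO3, DMF, rt) to 2,2-dimethyl-7-[(3-methylbut-2-en-1-yl)oxy]-4H-1,3-benzodioxin-4-one F5. Aqueous NaOH in THF would then open the ring to 4 with loss of acetone.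

Step 3. The acid-labile enol ether may hydrolyse during isolation, or may not separate cleanly from triphenylphosphine oxide. The fallback replaces the olefination by a condensation and the enol ether by an enamine; it sets out from acid 4 (activated to 9 as in step 4) and returns at 12. Commercial (3,4-dimethoxyphenyl)acetaldehyde and morpholine (4 Å molecular sieves, PhMe, rt) would give 4-[(E)-2-(3,4-dimethoxyphenyl)ethenyl]morpholine F6. Its C-acylation by 9 (Stork enamine acylation, i-Pr2NEt, CH2Cl2, 0 °C) and ring closure would give 3-(3,4-dimethoxyphenyl)-2-(morpholin-4-yl)-7-[(3-methylbut-2-en-1-yl)oxy]chroman-4-one F7, which should lose morpholine on warming to give 12.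

Further compounds
F1 | step 4 | 2-(3,4-dimethoxyphenyl)-3-{2-hydroxy-4-[(3-methylbut-2-en-1-yl)oxy]phenyl}-3-oxopropanoic acid (racemic) | COc1ccc(C(C(=O)O)C(=O)c2ccc(OCC=C(C)C)cc2O)cc1OC
F2 | step 4 | 2-(3,4-dimethoxyphenyl)-1-{2-hydroxy-4-[(3-methylbut-2-en-1-yl)oxy]phenyl}ethan-1-one | COc1ccc(CC(=O)c2ccc(OCC=C(C)C)cc2O)cc1OC
F3 | step 4 | 2-(3,4-dimethoxyphenyl)-3-(dimethylamino)-1-{2-hydroxy-4-[(3-methylbut-2-en-1-yl)oxy]phenyl}prop-2-en-1-one | CN(C)C=C(C(=O)c1ccc(OCC=C(C)C)cc1O)c1ccc(OC)c(OC)c1
F4 | step 1 | 7-hydroxy-2,2-dimethyl-4H-1,3-benzodioxin-4-one | CC1(C)OC(=O)c2ccc(O)cc2O1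
F5 | step 1 | 2,2-dimethyl-7-[(3-methylbut-2-en-1-yl)oxy]-4H-1,3-benzodioxin-4-one | CC1(C)OC(=O)c2ccc(OCC=C(C)C)cc2O1
F6 | step 3 | 4-[(E)-2-(3,4-dimethoxyphenyl)ethenyl]morpholine | COc1ccc(/C=C/N2CCOCC2)cc1OC
F7 | step 3 | 3-(3,4-dimethoxyphenyl)-2-(morpholin-4-yl)-7-[(3-methylbut-2-en-1-yl)oxy]chroman-4-one (racemic diastereomer mixture, no configuration drawn) | COc1ccc(C2C(N3CCOCC3)Oc3cc(OCC=C(C)C)ccc3C2=O)cc1OC
A1 | direct plan | 7-(benzyloxy)-4-oxo-4H-chromene-3-carbaldehyde | O=Cc1coc2cc(OCc3ccccc3)ccc2c1=O
A2 | direct plan | (E)-7-(benzyloxy)-3-(2-nitrovinyl)-4H-chromen-4-one | O=[N+]([O-])/C=C/c1coc2cc(OCc3ccccc3)ccc2c1=O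
A3 | direct plan | (±)-trans-7-(benzyloxy)-3-(3,4-dimethoxy-6-nitrocyclohex-3-en-1-yl)-4H-chromen-4-one (racemic, one enantiomer drawn) | COC1=C(OC)C[C@H]([N+](=O)[O-])[C@H](C1)c1coc2cc(OCc3ccccc3)ccc2c1=O
A4 | direct plan | 7-(benzyloxy)-3-(3,4-dimethoxyphenyl)-4H-chromen-4-one | COc1ccc(-c2coc3cc(OCc4ccccc4)ccc3c2=O)cc1OC
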